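**Retrosynthetic overview**
1. Target ⇐ O‑formylation ⇐ methanolysis of a macrolactone in which the target's own C18 carboxyl and C15 oxygen are tied together (a tether that leaves no trace).
2. Macrolactone ⇐ intramolecular Diels–Alder reaction of a ring‑B 1‑vinylcyclohexene whose C9 side chain ends in a methacrylate; ring A and the 11‑membered lactone ring close in one operation and the tether sets C4 and C5.
3. Triene ⇐ methacryloylation and ester reduction ⇐ Stille vinylation of the C10 enol triflate ⇐ E‑selective Horner–Wadsworth–Emmons reaction on a methyl ketone.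
4. Methyl ketone ⇐ Mukaiyama–Michael addition to methyl vinyl ketone (sets C9, trans to the C8 methyl) ⇐ asymmetric methyl conjugate addition to 2‑methylcyclohexenone (sets C8).
5. Ring order: ring B is bought as 2‑methylcyclohexenone; ring A and the lactone ring form together; the lactone ring is then opened.

Assumption: in step 1 the ligand enantiomer that gives the 3R product is used (sense of induction to be confirmed on the first batch); the target is taken as 4S,5R,8R,9S,13E as the SMILES reads.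
Notation: halimane numbering is used for positions. C4 bears Me and the carboxyl carbon C18, C5 bears H, the ring alkene is C1=C10, C8 bears Me, and C9 bears Me and the chain C11–C15.

**Step 1**
Reactants: 1 2‑methylcyclohex‑2‑en‑1‑one
Product: 3 (3R)‑trimethyl[(2,3‑dimethylcyclohex‑1‑en‑1‑yl)oxy]silane, via dimethylaluminium enolate 2 (not isolated)
Conditions: Me3Al (1.4 equiv), Cu(O2CC4H3S) (copper thiophene‑2‑carboxylate, 2 mol %), binaphthol‑derived bis(1‑phenylethyl)phosphoramidite ligand (4 mol %, enantiomer that gives 3R), Et2O, −30 °C; then Me3SiOTf, −30 °C to rt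
Reagents that add atoms: trimethylaluminium C[Al](C)C; trimethylsilyl trifluoromethanesulfonate C[Si](C)(C)OS(=O)(=O)C(F)(F)F
Why: Copper‑catalysed asymmetric conjugate addition of Me3Al sets C8 (R) under ligand control, and O‑silylation of the regiodefined aluminium enolate locks the tetrasubstituted enol ether needed for the next C–C bond.

**Step 2**
Reactants: 3 (3R)‑trimethyl[(2,3‑dimethylcyclohex‑1‑en‑1‑yl)oxy]silane; 4 methyl vinyl ketone (but‑3‑en‑2‑one)
Product: 5 (2S,3R)‑2,3‑dimethyl‑2‑(3‑oxobutyl)cyclohexan‑1‑one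
Conditions: BF3·OEt2 (1.0 equiv), iPrOH (1.0 equiv), CH2Cl2, −78 °C
Reagents that add atoms: none
Why: Mukaiyama–Michael addition of the silyl enol ether to the BF3‑activated enone; the electrophile enters anti to the pseudoaxial C8 methyl, so the quaternary C9 (S) carries the chain trans to that methyl and the two methyls are cis, as in the target.

**Step 3**
Reactants: 5 (2S,3R)‑2,3‑dimethyl‑2‑(3‑oxobutyl)cyclohexan‑1‑one; 6 triethyl phosphonoacetate
Product: 7 ethyl (2E)‑5‑[(1S,2R)‑1,2‑dimethyl‑6‑oxocyclohexyl]‑3‑methylpent‑2‑enoate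
Conditions: NaH, THF, 0 °C to rt; E isomer separated on silica
Reagents that add atoms: none
Why: Horner–Wadsworth–Emmons olefination takes place only at the unhindered methyl ketone (the ring ketone is neopentyl) and gives mainly the E enoate (about 5:1 expected; the Z isomer is removed here).

**Step 4**
Reactants: 7 ethyl (2E)‑5‑[(1S,2R)‑1,2‑dimethyl‑6‑oxocyclohexyl]‑3‑methylpent‑2‑enoate
Product: 8 ethyl (2E)‑5‑[(1S,6R)‑1,6‑dimethyl‑2‑{[(trifluoromethyl)sulfonyl]oxy}cyclohex‑2‑en‑1‑yl]‑3‑methylpent‑2‑enoate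
Conditions: Tf2O, 2,6‑di‑tert‑butyl‑4‑methylpyridine, CH2Cl2, 0 °C to rt
Reagents that add atoms: trifluoromethanesulfonic anhydride O=S(=O)(OS(=O)(=O)C(F)(F)F)C(F)(F)F
Why: Enol triflate formation under non‑basic conditions can give only the C10=C5 isomer because C9 is quaternary, and it avoids γ‑deprotonation of the enoate that a strong amide base would risk.

**Step 5**
Reactants: 8 ethyl (2E)‑5‑[(1S,6R)‑1,6‑dimethyl‑2‑{[(trifluoromethyl)sulfonyl]oxy}cyclohex‑2‑en‑1‑yl]‑3‑methylpent‑2‑enoate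
Product: 9 ethyl (2E)‑5‑[(1S,6R)‑2‑ethenyl‑1,6‑dimethylcyclohex‑2‑en‑1‑yl]‑3‑methylpent‑2‑enoate
Conditions: Bu3SnCH=CH2, Pd(PPh3)4 (5 mol %), LiCl (3 equiv), THF, 65 °C
Reagents that add atoms: tributyl(vinyl)stannane C=C[Sn](CCCC)(CCCC)CCCC
Why: Stille coupling of the vinyl triflate with the vinylstannane (chloride‑promoted) gives the 1‑vinylcyclohexene diene and touches no stereocentre.

**Step 6**
Reactants: 9 ethyl (2E)‑5‑[(1S,6R)‑2‑ethenyl‑1,6‑dimethylcyclohex‑2‑en‑1‑yl]‑3‑methylpent‑2‑enoate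
Product: 10 (2E)‑5‑[(1S,6R)‑2‑ethenyl‑1,6‑dimethylcyclohex‑2‑en‑1‑yl]‑3‑methylpent‑2‑en‑1‑ol
Conditions: iBu2AlH (2.5 equiv), CH2Cl2, −78 °C; aqueous potassium sodium tartrate work‑up
Reagents that add atoms: none
Why: 1,2‑Reduction of the enoate by the aluminium hydride gives the allylic alcohol with the E geometry kept; the conjugated diene is inert.

**Step 7**
Reactants: 10 (2E)‑5‑[(1S,6R)‑2‑ethenyl‑1,6‑dimethylcyclohex‑2‑en‑1‑yl]‑3‑methylpent‑2‑en‑1‑ol; 11 methacryloyl chloride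
Product: 12 (2E)‑5‑[(1S,6R)‑2‑ethenyl‑1,6‑dimethylcyclohex‑2‑en‑1‑yl]‑3‑methylpent‑2‑en‑1‑yl 2‑methylprop‑2‑enoate
Conditions: Et3N, DMAP (cat.), CH2Cl2, 0 °C; product stored with BHT
Reagents that add atoms: none
Why: DMAP‑catalysed O‑acylation places the dienophile on the C15 oxygen, so the future C18 carboxyl is tied to the C9 side chain.

**Step 8**
Reactants: 12 (2E)‑5‑[(1S,6R)‑2‑ethenyl‑1,6‑dimethylcyclohex‑2‑en‑1‑yl]‑3‑methylpent‑2‑en‑1‑yl 2‑methylprop‑2‑enoate
Product: 13 (4S,5R,8R,9S)‑halima‑1(10),13E‑dien‑18‑oic acid 18,15‑lactone (the target's decalin with the C4 carboxyl esterified by the C15 oxygen; the 11‑membered lactone bridges C4 and C9 on the β face)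
Conditions: PhMe (0.002 M), BHT (10 mol %), 180 °C, sealed vessel, 48 h
Reagents that add atoms: none
Why: Macrocyclising intramolecular Diels–Alder reaction (the class that closes 11‑ to 14‑membered rings together with a cyclohexene): the tether from the β‑oriented C9 chain can deliver the methacrylate only to the β face with the carbonyl endo, anti to the pseudoaxial C9 methyl, which sets C5 (H α) and C4 (carboxyl β, methyl α) in one event with the electronically preferred C4–C5/C3–C2 pairing.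

**Step 9**
Reactants: 13 (4S,5R,8R,9S)‑halima‑1(10),13E‑dien‑18‑oic acid 18,15‑lactone
Product: 14 methyl (1S,5S,6R,8aR)‑5‑[(3E)‑5‑hydroxy‑3‑methylpent‑3‑en‑1‑yl]‑1,5,6‑trimethyl‑1,2,3,5,6,7,8,8a‑octahydronaphthalene‑1‑carboxylate
Conditions: NaOMe (0.3 equiv), MeOH/THF, 60 °C
Reagents that add atoms: methanol CO
Why: Methoxide‑catalysed transesterification opens the strained macrolactone to the C4 methyl ester and the free C15 alcohol; C4 is quaternary, so nothing can epimerise.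

**Step 10**
Reactants: 14 methyl (1S,5S,6R,8aR)‑5‑[(3E)‑5‑hydroxy‑3‑methylpent‑3‑en‑1‑yl]‑1,5,6‑trimethyl‑1,2,3,5,6,7,8,8a‑octahydronaphthalene‑1‑carboxylate
Product: 15 methyl (1S,5S,6R,8aR)‑5‑[(3E)‑5‑(formyloxy)‑3‑methylpent‑3‑en‑1‑yl]‑1,5,6‑trimethyl‑1,2,3,5,6,7,8,8a‑octahydronaphthalene‑1‑carboxylate (CNP0188193.1)
Conditions: HCO2H, DCC, DMAP (cat.), CH2Cl2, 0 °C to rt
Reagents that add atoms: formic acid O=CO
Why: Carbodiimide‑mediated (Steglich) esterification formylates the unhindered primary allylic alcohol under neutral conditions that leave the methyl ester and both alkenes alone.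

**Compound list**
1 | 2‑methylcyclohex‑2‑en‑1‑one | CC1=CCCCC1=O | starting material
2 | dimethylaluminium (3R)‑2,3‑dimethylcyclohex‑1‑en‑1‑olate (formed in the flask in step 1) | C[Al](C)OC1=C(C)[C@H](C)CCC1 | intermediate
3 | (3R)‑trimethyl[(2,3‑dimethylcyclohex‑1‑en‑1‑yl)oxy]silane | C[Si](C)(C)OC1=C(C)[C@H](C)CCC1 | intermediate
4 | methyl vinyl ketone (but‑3‑en‑2‑one) | CC(=O)C=C | starting material
5 | (2S,3R)‑2,3‑dimethyl‑2‑(3‑oxobutyl)cyclohexan‑1‑one | O=C1CCC[C@@H](C)[C@]1(C)CCC(C)=O | intermediate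
6 | triethyl phosphonoacetate | CCOC(=O)CP(=O)(OCC)OCC | starting material
7 | ethyl (2E)‑5‑[(1S,2R)‑1,2‑dimethyl‑6‑oxocyclohexyl]‑3‑methylpent‑2‑enoate | O=C1CCC[C@@H](C)[C@]1(C)CC/C(C)=C/C(=O)OCC | intermediate
8 | ethyl (2E)‑5‑[(1S,6R)‑1,6‑dimethyl‑2‑{[(trifluoromethyl)sulfonyl]oxy}cyclohex‑2‑en‑1‑yl]‑3‑methylpent‑2‑enoate | O=S(=O)(OC1=CCC[C@@H](C)[C@]1(C)CC/C(C)=C/C(=O)OCC)C(F)(F)F | intermediate
9 | ethyl (2E)‑5‑[(1S,6R)‑2‑ethenyl‑1,6‑dimethylcyclohex‑2‑en‑1‑yl]‑3‑methylpent‑2‑enoate | C=CC1=CCC[C@@H](C)[C@]1(C)CC/C(C)=C/C(=O)OCC | intermediate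
10 | (2E)‑5‑[(1S,6R)‑2‑ethenyl‑1,6‑dimethylcyclohex‑2‑en‑1‑yl]‑3‑methylpent‑2‑en‑1‑ol | C=CC1=CCC[C@@H](C)[C@]1(C)CC/C(C)=C/CO | intermediate
11 | methacryloyl chloride | CC(=C)C(Cl)=O | starting material
12 | (2E)‑5‑[(1S,6R)‑2‑ethenyl‑1,6‑dimethylcyclohex‑2‑en‑1‑yl]‑3‑methylpent‑2‑en‑1‑yl 2‑methylprop‑2‑enoate | C=CC1=CCC[C@@H](C)[C@]1(C)CC/C(C)=C/COC(=O)C(C)=C | intermediate
13 | (4S,5R,8R,9S)‑halima‑1(10),13E‑dien‑18‑oic acid 18,15‑lactone | O=C3[C@@]1(C)CCC=C2[C@H]1CC[C@@H](C)[C@]2(C)CC/C(C)=C/CO3 | intermediate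
14 | methyl (1S,5S,6R,8aR)‑5‑[(3E)‑5‑hydroxy‑3‑methylpent‑3‑en‑1‑yl]‑1,5,6‑trimethyl‑1,2,3,5,6,7,8,8a‑octahydronaphthalene‑1‑carboxylate | COC(=O)[C@@]1(C)CCC=C2[C@H]1CC[C@@H](C)[C@]2(C)CC/C(C)=C/CO | intermediate
15 | methyl (1S,5S,6R,8aR)‑5‑[(3E)‑5‑(formyloxy)‑3‑methylpent‑3‑en‑1‑yl]‑1,5,6‑trimethyl‑1,2,3,5,6,7,8,8a‑octahydronaphthalene‑1‑carboxylate | COC(=O)[C@@]1(C)CCC=C2[C@H]1CC[C@@H](C)[C@]2(C)CC/C(C)=C/COC=O | target

**Totals**
Total step count: 10. Longest linear sequence: 10 steps (1 to 15).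

**Three steps most likely to fail**

Step 8 (macrocyclising Diels–Alder). The 11‑membered lactone ring holds an E alkene and is stretched across the β face, so oligomerisation or no reaction is possible.

Step 2 (Michael addition that builds the quaternary C9). Polymerisation of the enone or poor trans selectivity could erode the yield. The fallback sets out from 3 and comes back at 5. MeLi (THF, 0 °C) converts 3 into lithium (3R)‑2,3‑dimethylcyclohex‑1‑en‑1‑olate F1. Alkylation with 1,3‑dichlorobut‑2‑ene, a reactive allylic chloride that also enters trans to the C8 methyl, gives (2S,3R)‑2‑(3‑chlorobut‑2‑en‑1‑yl)‑2,3‑dimethylcyclohexan‑1‑one F2. Hydrolysis of the vinyl chloride (conc. H2SO4, 0 °C) unmasks the methyl ketone and gives 5 (Wichterle sequence).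

Step 9 (methanolysis at a hindered, α‑quaternary lactone carbonyl). Methoxide attack may be too slow. The fallback sets out from 13 and comes back at 15, and it replaces acyl substitution by hydride reduction and re‑oxidation:
- LiAlH4 (THF, 0 °C) gives (4S,5R,8R,9S)‑halima‑1(10),13E‑diene‑15,18‑diol F3.
- The unhindered allylic C15 hydroxyl is formylated selectively over the neopentyl C18 hydroxyl (HCO2H 1.0 equiv, DCC, DMAP, −20 °C) to (4S,5R,8R,9S)‑18‑hydroxyhalima‑1(10),13E‑dien‑15‑yl formate F4.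
- Dess–Martin periodinane gives (4S,5R,8R,9S)‑18‑oxohalima‑1(10),13E‑dien‑15‑yl formate F5.
- NaClO2, NaH2PO4 and 2‑methylbut‑2‑ene in tBuOH/H2O give (4S,5R,8R,9S)‑15‑(formyloxy)halima‑1(10),13E‑dien‑18‑oic acid F6.
- Me3SiCHN2 in MeOH/PhMe methylates the acid to 15.

**Further compounds**
F1 | step 2 | lithium (3R)‑2,3‑dimethylcyclohex‑1‑en‑1‑olate | [Li]OC1=C(C)[C@H](C)CCC1
F2 | step 2 | (2S,3R)‑2‑(3‑chlorobut‑2‑en‑1‑yl)‑2,3‑dimethylcyclohexan‑1‑one (E/Z mixture at the chloroalkene) | O=C1CCC[C@@H](C)[C@]1(C)CC=C(C)Cl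
F3 | step 9 | (4S,5R,8R,9S)‑halima‑1(10),13E‑diene‑15,18‑diol | OC[C@@]1(C)CCC=C2[C@H]1CC[C@@H](C)[C@]2(C)CC/C(C)=C/CO
F4 | step 9 | (4S,5R,8R,9S)‑18‑hydroxyhalima‑1(10),13E‑dien‑15‑yl formate | OC[C@@]1(C)CCC=C2[C@H]1CC[C@@H](C)[C@]2(C)CC/C(C)=C/COC=O
F5 | step 9 | (4S,5R,8R,9S)‑18‑oxohalima‑1(10),13E‑dien‑15‑yl formate | O=C[C@@]1(C)CCC=C2[C@H]1CC[C@@H](C)[C@]2(C)CC/C(C)=C/COC=O
F6 | step 9 | (4S,5R,8R,9S)‑15‑(formyloxy)halima‑1(10),13E‑dien‑18‑oic acid | OC(=O)[C@@]1(C)CCC=C2[C@H]1CC[C@@H](C)[C@]2(C)CC/C(C)=C/COC=O
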